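Assumption: I read the SMILES as one lactone carbonyl carbon, 31 CH2 groups and the ring oxygen (oxacyclotritriacontan-2-one, C32H62O2, 33-membered ring); the molecule is achiral, so there is no stereocentre to set.

**Retrosynthetic overview**
- Target (C1 = lactone C=O, C32 = OCH2) ⇒ Raney-nickel hydrodesulfurization of a 2,5-thiophene-bridged macrolactone. This is the key step: the aromatic ring is destroyed, sulfur is excised, and the four thiophene carbons become C17–C20.
- Thiophene-bridged macrolactone ⇒ [1+1] double Negishi cyclocoupling of 2,5-dibromothiophene with an α,ω-bis(bromozincio) ester. The ring closes through two C(sp2)–C(sp3) bonds (C16–C17 and C20–C21), not through the ester C–O bond.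
- Bis-zinc ester ⇒ 12-bromododecyl 16-bromohexadecanoate ⇒ 16-bromohexadecanoic acid + 12-bromododecan-1-ol (plain intermolecular esterification).
- 2,5-Dibromothiophene ⇒ thiophene + NBS.
- Ring order: the macrocycle is formed once, in the cyclocoupling; the thiophene ring is then erased in the last step, leaving only the 33-membered lactone.

**Route**

Step 1
Reactants: 1 thiophene
Product: 3 2,5-dibromothiophene, via 2-bromothiophene 2 (not isolated)
Conditions: NBS (2.05 equiv), DMF, 0 °C → rt, dark; distil
Reagents that add atoms: N-bromosuccinimide, O=C1CCC(=O)N1Br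
Why: Electrophilic aromatic bromination (SEAr) occurs at the α-positions of thiophene, and the 2-bromo intermediate is brominated again at the remaining α-position C5, so two equivalents of NBS give the 2,5-dibromide; no stereocentre.

Step 2
Reactants: 4 16-bromohexadecanoic acid; 5 12-bromododecan-1-ol
Product: 6 12-bromododecyl 16-bromohexadecanoate
Conditions: TsOH·H2O (5 mol%), toluene, reflux, Dean–Stark (1:1 stoichiometry)
Reagents that add atoms: none
Why: Fischer esterification driven to completion by azeotropic removal of water, with both primary C–Br bonds inert to catalytic acid; no stereocentre.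

Step 3
Reactants: 6 12-bromododecyl 16-bromohexadecanoate; 3 2,5-dibromothiophene
Product: 10 thiophene-bridged macrolactone 14-oxa-1(2,5)-thiophenacyclotriacontaphan-15-one, via bis(bromozincio) ester 7 (not isolated), via acyl-side monocoupled zinc reagent 8 (not isolated), via alkoxy-side monocoupled zinc reagent 9 (not isolated)
Conditions: Zn dust (3 equiv), I2 (5 mol%), DMA, 80 °C, 4 h; then 7 and 3 (1.0 equiv) co-added by syringe pump over 16 h to Pd(OAc)2 (10 mol%), SPhos (20 mol%), THF, 50 °C, final 2 mM
Reagents that add atoms: none
Why: Proposed new method: a [1+1] double Negishi cyclocoupling in which zinc insertion gives an ester-tolerant bis(alkylzinc bromide), the first Pd(0)-catalysed alkyl–thienyl coupling is intermolecular, and the resulting ω-zincioalkyl bromothiophene (8 or 9) then closes the ring by oxidative addition, intramolecular transmetalation and reductive elimination, which at 2 mM should outrun chain growth because the effective molarity of a strain-free ring of more than 30 members is roughly 10–50 mM; the closest known reactions are the Tamao–Kumada cyclocoupling of di-Grignard reagents with dihaloarenes to cyclophanes and the ordinary alkylzinc–bromothiophene Negishi coupling; no stereocentre.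

Step 4
Reactants: 10 thiophene-bridged macrolactone
Product: 11 oxacyclotritriacontan-2-one (dotriacontan-32-olide)
Conditions: Raney Ni (W-2, washed neutral, ca. 15 g per g of 10), H2 (1 atm), THF, 60 °C; filter through Celite
Reagents that add atoms: none
Why: Key step, a Raney-nickel reductive desulfurization (Mozingo-type hydrodesulfurization) in which nickel cleaves both C–S bonds, sulfur stays on the metal as nickel sulfide and adsorbed hydrogen saturates the C4 unit, so the thiophene becomes the four CH2 groups C17–C20 while the saturated lactone is inert in an alcohol-free neutral medium at 1 atm H2; no stereocentre.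

**Compound list**
1 | thiophene | c1ccsc1 | starting material
2 | 2-bromothiophene | Brc1cccs1 | intermediate (not isolated)
3 | 2,5-dibromothiophene | Brc1ccc(Br)s1 | intermediate
4 | 16-bromohexadecanoic acid | OC(=O)CCCCCCCCCCCCCCCBr | starting material
5 | 12-bromododecan-1-ol | OCCCCCCCCCCCCBr | starting material
6 | 12-bromododecyl 16-bromohexadecanoate | BrCCCCCCCCCCCCCCCC(=O)OCCCCCCCCCCCCBr | intermediate
7 | 12-(bromozincio)dodecyl 16-(bromozincio)hexadecanoate | Br[Zn]CCCCCCCCCCCCCCCC(=O)OCCCCCCCCCCCC[Zn]Br | intermediate (not isolated)
8 | 12-(bromozincio)dodecyl 16-(5-bromothiophen-2-yl)hexadecanoate | Brc1ccc(s1)CCCCCCCCCCCCCCCC(=O)OCCCCCCCCCCCC[Zn]Br | intermediate (not isolated)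
9 | 12-(5-bromothiophen-2-yl)dodecyl 16-(bromozincio)hexadecanoate | Br[Zn]CCCCCCCCCCCCCCCC(=O)OCCCCCCCCCCCCc1ccc(Br)s1 | intermediate (not isolated)
10 | 14-oxa-1(2,5)-thiophenacyclotriacontaphan-15-one (lactone of 16-[5-(12-hydroxydodecyl)thiophen-2-yl]hexadecanoic acid) | O=C1CCCCCCCCCCCCCCCc2ccc(s2)CCCCCCCCCCCCO1 | intermediate
11 | oxacyclotritriacontan-2-one (dotriacontan-32-olide) | O=C1CCCCCCCCCCCCCCCCCCCCCCCCCCCCCCCO1 | target

**Count**
Total step count: 4.
Longest linear sequence: 3 steps (1 → 3 → 10 → 11; the arm 4 + 5 → 6 → 10 → 11 is equally long).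

**Steps most likely to fail**

1. Step 3 (the [1+1] cyclocoupling). The risks are chain growth to linear or [2+2] oligomers, capping of both zinc ends by two dibromide molecules, and protonolysis of the dilute organozinc.
 Fallback: a purely intramolecular ring closure. It sets out from 1, 5 and 4 and comes back to the route at 9 (and from there at 10). Thiophene 1 is lithiated (n-BuLi, THF, 0 °C) to 2-thienyllithium F1. F1 (2.2 equiv; the first equivalent only removes the hydroxyl proton) is alkylated by 5 in refluxing THF to give 12-(thiophen-2-yl)dodecan-1-ol F2. Fischer esterification of F2 with 4 gives 12-(thiophen-2-yl)dodecyl 16-bromohexadecanoate F3. NBS (1.0 equiv, DMF, 0 °C) brominates the free α-position to give 12-(5-bromothiophen-2-yl)dodecyl 16-bromohexadecanoate F4. Zn dust/I2 in DMA at 70 °C inserts only into the alkyl bromide, since the electron-rich thienyl bromide needs LiCl or a cobalt catalyst. This gives 9 as a single species, which is added slowly to Pd(OAc)2/SPhos in THF and closes to 10 by intramolecular Negishi coupling.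

2. Step 4 (desulfurization inside the macrolactone). The risks are residual olefin, lactone cleavage by basic nickel, and loss by adsorption on the large nickel excess.
 Fallback: desulfurize the open chain and re-close. It sets out from 10 and comes back at 11. Saponification (LiOH, THF–H2O, then acid) gives 16-[5-(12-hydroxydodecyl)thiophen-2-yl]hexadecanoic acid F5. Raney Ni on its sodium salt in refluxing aqueous NaOH–EtOH, then acid, gives 32-hydroxydotriacontanoic acid F6. Yamaguchi activation (2,4,6-trichlorobenzoyl chloride, Et3N, THF) gives 32-hydroxydotriacontanoic 2,4,6-trichlorobenzoic anhydride F7, which is added slowly to DMAP in refluxing toluene (1 mM) and lactonizes to 11.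

3. Step 1 (dibromination). Mono- or tribrominated thiophene would upset the exact 1:1 stoichiometry that the cyclocoupling needs.
 Fallback: a deprotonation route instead of SEAr. It sets out from 1 and comes back at 3. Thiophene is doubly deprotonated (n-BuLi 2.4 equiv, TMEDA, hexane, reflux) to 2,5-dilithiothiophene F8, which is quenched with 1,2-dibromoethane (−78 °C → rt) to give 3 as the only regioisomer.

**Further compounds**
F1 | step 3 | 2-thienyllithium | [Li]c1cccs1
F2 | step 3 | 12-(thiophen-2-yl)dodecan-1-ol | OCCCCCCCCCCCCc1cccs1
F3 | step 3 | 12-(thiophen-2-yl)dodecyl 16-bromohexadecanoate | BrCCCCCCCCCCCCCCCC(=O)OCCCCCCCCCCCCc1cccs1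
F4 | step 3 | 12-(5-bromothiophen-2-yl)dodecyl 16-bromohexadecanoate | BrCCCCCCCCCCCCCCCC(=O)OCCCCCCCCCCCCc1ccc(Br)s1
F5 | step 4 | 16-[5-(12-hydroxydodecyl)thiophen-2-yl]hexadecanoic acid | OC(=O)CCCCCCCCCCCCCCCc1ccc(CCCCCCCCCCCCO)s1
F6 | step 4 | 32-hydroxydotriacontanoic acid | OC(=O)CCCCCCCCCCCCCCCCCCCCCCCCCCCCCCCO
F7 | step 4 | 32-hydroxydotriacontanoic 2,4,6-trichlorobenzoic anhydride | OCCCCCCCCCCCCCCCCCCCCCCCCCCCCCCCC(=O)OC(=O)c1c(Cl)cc(Cl)cc1Cl
F8 | step 1 | 2,5-dilithiothiophene | [Li]c1ccc([Li])s1
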